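If target passes into over-reaction product by a first-order step, as the list of suspects has it, that product forms at a constant times the target present, and the ratio asked for depends on how the feed of target compares with this drain. On the same list, substrate under free catalyst goes reversibly to intermediate, and intermediate with partner and second catalyst gives target.

| flask | substrate | partner | free catalyst | second catalyst | remark | time |
|---|---|---|---|---|---|---|
| north-east | 20 mM | 60 mM | 40 µM | 0.92 mM | the very flask that is asked about, followed so far |  |
| flask | 20 mM | 60.0 mM | 40 µM | 0.92 mM |  | 15 d |

north-east run (percent of the substrate charged)

| time / d | over-reaction product / % | target / % |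
|---|---|---|
| 0.625 | 7 | 12 |
| 1.67 | 18 | 20 |
| 3.00 | 35 | 17 |
| 5.00 | 59 | 14 |

(standard deviation of a reading: 1.5 percentage points)

- on the list of suspects stand: target -> over-reaction product; partner + second catalyst + intermediate -> second catalyst + target; substrate + free catalyst <-> free catalyst + intermediate

1. ratio of over-reaction product to target at 2.5 h
2. ratio of over-reaction product to target at 30 h
3. ratio of over-reaction product to target at 15 d
4. which of over-reaction product and target there is more of at 15 d

Amounts are fractions of the substrate charged: P target, O over-reaction product, R the rest. Between the last two readings, O gains per day, against mean P:

k = 0.774 /d

This k, a reading with the scatter of the readings, is the drain constant. Over the same days R fades at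

s = 0.288 /d

which is slower than the drain.

Two extremes can be solved in the head. With a steady feed:

O/P = (kt − 1 + e^(−kt)) / (1 − e^(−kt)), which starts as kt/2

With all the target present at once:

O/P = e^(kt) − 1

I take the feed to fade from a nearly steady start, as the rest in the readings fades, so my estimate lies towards the first extreme while st is small. At 2.5 h, st is small, and my estimate of the ratio is 0.0403. At 30 h the extremes give 0.561 and 1.63, and my estimate sits just above the lower one. Late on, target follows the fading rest, P = Rs/(k − s), a quasi-steady state. Carrying R forward at s, I estimate R at 1.52 % at 15 d, P at 0.899 % and the ratio at about 109.

The forecast gives 0.08, 0.62 and 85, with over-reaction product ahead. Its early and late values differ from mine; of the early one it says: “That point hints product may form faster early, perhaps nearly zero-order, so I widen the early range upward.”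

The flask gives 0.0352, 0.604 and 80.5, with over-reaction product ahead.

    target → over-reaction product (k = 0.0320 /h)
    partner + second catalyst + intermediate → second catalyst + target (k = 650 /M²/h)
    substrate + free catalyst ⇌ free catalyst + intermediate (K = 0.560, k = 21000 /M/h)

At 15 d the flask's target has a half-life of 0.90 d by its own step, shorter than the 3.28 d of the flask's slowest mode. The drain constant applied to the flask's 1.19 % of target, against the 4.35 % not yet over-reaction product, gives a fade half-life of 3.28 d. The same reckoning for the neighbour charged with 100 mM of partner, from its 0.204 % of target, gives 1.69 d, and its ratio stands at 487.

(The data are simulated for substances that don't exist; noise was put on by code.)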